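## Structural features

The target is a stilbenolignan built on a 2,3-dihydro-1,4-benzodioxine. The dioxane ring is fused to benzo ring B, and ring B carries an (E)-ethenyl bridge to a 3,5-dihydroxyphenyl ring (ring C), para to its oxygen Ob and meta to Oa. The two dioxane carbons are neighbouring stereocentres: Cα (R) bears ring A (4-hydroxy-3,5-dimethoxyphenyl) and Oa, Cβ (R) bears the hydroxymethyl carbon Cγ and Ob, and the two substituents are trans. The fragile points are the Cα–Oa bond, the stilbene and the three phenols. Cα–Oa is a benzylic aryl ether para to the ring A oxygen, so it can ionise in acid and can open through a para-quinone methide once the ring A phenoxide is free; the stilbene is sensitive to hydrogenation, acid and light. The real difficulty is not the carbon skeleton but placing each catechol oxygen of ring B on the correct dioxane carbon and fixing both stereocentres absolutely, with no later step able to epimerise Cα. The feature exploited is that Cβ carries Ob and the CγH2OH group, which is the pattern left when an aryloxide opens a Cβ–Cγ epoxide at its inner carbon; the key step lets the ring B hydroxyl para to the formyl group do this.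

The stereochemical chain was checked: a (2S,3S) epoxy alcohol, inversion at Cα, retention at Cβ on forming the terminal epoxide and inversion at Cβ on ring closure end at the trans (2R,3R) dioxane of the target, so the configurations of precursor and product of the key step need no correction. What is changed is the mask on the ring A oxygen: a methoxymethyl acetal replaces a hydrogenolysis-labile ether, so ring A stays masked through every basic step and is released together with ring C at the end.

## Logic of the disconnections

**17 to 16.** The bonds cut are the three aryl O–CH2OCH3 bonds, one on ring A and two on ring C. They are cut last because the phenols must stay masked until the stilbene exists, and one acetal type on both rings lets a single operation finish the synthesis. The gain is that every earlier step runs on non-ionisable arenes; a benzyl ether on ring A would instead have to leave by hydrogenolysis before the alkene is made, next to a formyl group and a benzylic C–O bond, and the freed phenol would then meet the base of the olefination. The demand on the forward step is that the acid cleaves three acetals without ionising Cα–Oa or touching the stilbene.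

**16 to 11 and 15.** The bond cut is the central C=C bond of the stilbene. Cutting here is convergent and separates ring C from the stereodefined core. The gain is two fragments of similar size, one carrying all the stereochemistry and one achiral. The demand is an (E)-selective olefination that tolerates the free primary hydroxyl of 11 and leaves Cα and Cβ alone.

**15 to 14, 13 and 12.** The bonds cut are the benzylic C–P bond, then the C–Br bond, then the two aryl O–CH2OCH3 bonds. These are routine functional group changes chosen so that ring C carries the same acetal as ring A. The gain is a commercial triol as the source of ring C. The demand is that the two phenols of 12 are masked selectively in the presence of its benzylic hydroxyl, and that the bromination is neutral enough for the acetals.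

**11 to 10.** The bond cut is Ob–Cβ, which also opens the dioxane ring. Cutting here turns the 1,2-relationship of Ob and the Cγ hydroxyl into a terminal epoxide, so the ring closure becomes a stereospecific SN2 event. The gain is that the second stereocentre no longer has to be made: it is inherited, with inversion, from the epoxide. The demand is attack at the inner epoxide carbon (six-membered ring) and not at Cγ, with one nucleophile only.

**10 to 9.** The bond cut is the allyl–O bond on the future Ob. The nucleophilic oxygen has to stay masked until the epoxide exists, otherwise it could attack the sulfonate of 8 directly. The gain is a stable, storable epoxide. The demand is a neutral deprotection that spares the epoxide and the formyl group and does not generate the phenoxide prematurely.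

**9 to 7 through 8.** The bond cut is the epoxide O–Cγ bond, which reveals a 1,2-diol. The terminal epoxide is a dehydrated diol, and the diol is what an epoxy alcohol gives on opening. The gain is that the Cβ–O bond is never broken in this operation, so Cβ keeps its configuration. The demand is selective activation of the primary hydroxyl.

**7 to 4 and 6.** The bond cut is Cα–Oa. This is the convergent union of the ring A and ring B fragments, and the only free hydroxyl of 6 becomes Oa, which settles the regiochemistry of ring B. The gain is two simple pieces, one chiral epoxy alcohol and one achiral phenol. The demand is attack at the benzylic carbon of 4 with clean inversion.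

**6 to 5.** The bond cut is the allyl–O bond. The two hydroxyls of 5 differ in acidity, so they can be told apart in one step. The gain is a commercial catechol. The demand is alkylation only at the hydroxyl para to the formyl group.

**4 to 3.** The bonds cut are the two C–O bonds of the epoxide. A reagent-controlled epoxidation of an (E)-allylic alcohol sets both stereocentres at once. The gain is an achiral alkene. The demand is high face selectivity and survival of an electron-rich aryl epoxide under the epoxidation conditions.

**3 to 2 and 1.** The bonds cut are the two C–H bonds introduced on reduction of the ester, then the acetal O–C bond and the ester O–C bond. One alkylating agent masks the phenol and turns the acid into a reducible ester. The gain is a commercial cinnamic acid with the (E) alkene already in place. The demand is 1,2-reduction without touching the alkene or the aryl acetal.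

## Other disconnections considered

**Alternative 1:** The cut goes through two C–C bonds of ring B, so the benzo ring is made last on a preformed dioxane. The lactone A1, (5R,6R)-5-[4-(benzyloxy)-3,5-dimethoxyphenyl]-6-{[(tert-butyldimethylsilyl)oxy]methyl}-1,4-dioxan-2-one, would be converted into its O-silyl ketene acetal. This would add as an electron-rich dienophile across C-3 and C-6 of methyl coumalate A2; loss of CO2 and of t-BuMe2SiOH would then aromatise the adduct to the ester A3, methyl (2R,3R)-3-[4-(benzyloxy)-3,5-dimethoxyphenyl]-2-[(tert-butyldimethylsilyloxy)methyl]-2,3-dihydro-1,4-benzodioxine-6-carboxylate.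

- In its favour: both stereocentres sit in a saturated ring before any aromatic chemistry, the two oxygens of ring B never have to be told apart by protecting groups, and there is no question of ring size.
- Against it here: A1 needs its own synthesis (a stereodefined 1-aryl-glycerol unit, O-alkylation with a glycolate unit, lactonisation), which is no shorter than the path to 10. The position of the ester relative to Ob rests on the orientation of a cycloaddition, an electronic preference and not a structural certainty. A3 is an ester and needs two redox adjustments before the olefination. The benzyl ether on ring A brings back a hydrogenolysis next to the sensitive groups.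
- Comparison: on structure the two plans are equal, since both deliver the trans dioxane with both centres defined beforehand. On mechanism the alternative is the better on one point, because it has no 6-exo against 7-endo issue and no catechol differentiation, but it replaces a simple SN2 step by a three-event cascade at high temperature. On step economy the chosen plan is shorter after the key step.

**Alternative 2:** The cut is the Oa–Cα bond, with Cα at the CH2 level in A4, 3-hydroxy-4-{[(2S)-1-hydroxy-3-(4-hydroxy-3,5-dimethoxyphenyl)propan-2-yl]oxy}benzaldehyde, whose single stereocentre would come from a glycidol enantiomer. Ag2O (monovalent silver) would oxidise ring A to its para-quinone methide, and the neighbouring ring B hydroxyl would add to Cα in the 6-exo-trig mode to give A5, (2R,3R)-3-(4-hydroxy-3,5-dimethoxyphenyl)-2-(hydroxymethyl)-2,3-dihydro-1,4-benzodioxine-6-carbaldehyde.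

- In its favour: it is short, needs no protecting group on ring A, takes Cβ from the chiral pool, and the trans isomer is the more stable one.
- Against it here: Cα would be created under substrate control, so the trans preference is a tendency and not the consequence of a stereospecific step. Ag2O can also oxidise the formyl group, and the quinone methide can be trapped by water or by a second phenol. A5 would carry a free ring A phenol into the basic olefination, where Cα can reopen.
- Comparison: on step economy and protecting group economy the alternative is the better. On Cβ the two are equal, both absolute. On structure and mechanism the chosen plan is stronger, because both centres follow from SN2 inversions and the oxidant-sensitive groups never meet an oxidant.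

**Alternative 3:** The cut is the aryl C–Ob bond. In A6, 3-{[(2R)-3-(benzyloxy)-2-hydroxy-1-(4-hydroxy-3,5-dimethoxyphenyl)propyl]oxy}-4-fluorobenzaldehyde (either configuration at Cα), K2CO3 in DMF would turn the Cβ hydroxyl into an alkoxide that displaces fluoride para to the formyl group through a Meisenheimer complex. With ring A free, Cα could open and reclose through the quinone methide and would be expected to settle trans, giving A7, (2R,3R)-2-[(benzyloxy)methyl]-3-(4-hydroxy-3,5-dimethoxyphenyl)-2,3-dihydro-1,4-benzodioxine-6-carbaldehyde.

- In its favour: the regiochemistry is a structural certainty, since the fluorine marks the carbon of Ob. No other ring size is possible. The formyl group, which weakens the nucleophile in the chosen plan, here activates the electrophile. Only Cβ has to be made enantiopure.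
- Against it here: a single formyl group, opposed by an ortho alkoxy donor, is weak activation for a secondary alkoxide, so forcing conditions are likely. Under them the free ring A phenoxide of open-chain A6 can expel the ring B aryloxide before closure, and the fragments then separate. The trans outcome is an equilibrium position. The benzyl ether on Cγ must later be removed without hydrogenating the stilbene.
- Comparison: on regiochemical certainty and on the role of the formyl group the alternative is the better. On structure the two are equal, one six-membered ring and one bond formed. On mechanism the chosen plan relies on kinetic, stereospecific inversion instead of thermodynamic correction. Step economy is similar.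

Key step: step 8

Remark on the chemistry: chloromethyl methyl ether, allyl bromide, Ti(OiPr)4, L-(+)-diethyl tartrate, Pd(PPh3)4 and the other reagents are taken as commercial; only 1, 5 and 12 count as starting materials.

## Route

Step 1
Reactants: 1 sinapic acid, (2E)-3-(4-hydroxy-3,5-dimethoxyphenyl)prop-2-enoic acid
Product: 2 methoxymethyl (2E)-3-[3,5-dimethoxy-4-(methoxymethoxy)phenyl]prop-2-enoate
Conditions: MOMCl (2.5 equiv), i-Pr2NEt (3 equiv), CH2Cl2, 0 °C → rt
Reagents that add atoms: chloromethyl methyl ether, COCCl (two equivalents are incorporated)
Why: Carboxylate and hindered phenoxide are both O-alkylated by the chloromethyl ether under amine base (Williamson-type acetal formation), so one operation masks the phenol as a base-stable acetal and turns the acid into a reducible ester.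

Step 2
Reactants: 2 methoxymethyl (2E)-3-[3,5-dimethoxy-4-(methoxymethoxy)phenyl]prop-2-enoate
Product: 3 (2E)-3-[3,5-dimethoxy-4-(methoxymethoxy)phenyl]prop-2-en-1-ol
Conditions: i-Bu2AlH (2.5 equiv), CH2Cl2, −78 → 0 °C
Reagents that add atoms: none
Why: 1,2-Reduction of an α,β-unsaturated ester by i-Bu2AlH at low temperature should give the (E)-allylic alcohol without touching the alkene or the aryl acetal.

Step 3
Reactants: 3 (2E)-3-[3,5-dimethoxy-4-(methoxymethoxy)phenyl]prop-2-en-1-ol
Product: 4 {(2S,3S)-3-[3,5-dimethoxy-4-(methoxymethoxy)phenyl]oxiran-2-yl}methanol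
Conditions: Ti(OiPr)4 (10 mol %), L-(+)-diethyl tartrate (12 mol %), t-BuOOH (2 equiv, in decane), 4 Å molecular sieves, CH2Cl2, −20 °C
Reagents that add atoms: tert-butyl hydroperoxide, CC(C)(C)OO (delivers the epoxide oxygen)
Why: Sharpless asymmetric epoxidation: with the L-(+)-tartrate the titanium tartrate peroxide complex delivers oxygen to the face of the (E)-allylic alcohol that gives the (2S,3S) epoxy alcohol, which sets both stereocentres. Catalytic titanium with molecular sieves limits Lewis acid opening of the aryl epoxide, and ring A is only a moderate donor because its acetal oxygen is twisted out of conjugation by the two flanking methoxy groups.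

Step 4
Reactants: 5 3,4-dihydroxybenzaldehyde
Product: 6 3-hydroxy-4-(prop-2-en-1-yloxy)benzaldehyde
Conditions: allyl bromide (1.05 equiv), NaHCO3 (1.5 equiv), NaI (cat.), DMF, 40 °C
Reagents that add atoms: allyl bromide, C=CCBr
Why: The hydroxyl para to the formyl group is the more acidic one, so a weak base ionises it selectively and Williamson alkylation occurs at O-4; O-3, the future Oa, stays free.

Step 5
Reactants: 4 {(2S,3S)-3-[3,5-dimethoxy-4-(methoxymethoxy)phenyl]oxiran-2-yl}methanol; 6 3-hydroxy-4-(prop-2-en-1-yloxy)benzaldehyde (1.5 equiv)
Product: 7 3-{[(1R,2S)-1-[3,5-dimethoxy-4-(methoxymethoxy)phenyl]-2,3-dihydroxypropyl]oxy}-4-(prop-2-en-1-yloxy)benzaldehyde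
Conditions: Ti(OiPr)4 (1.5 equiv), CH2Cl2, rt → 40 °C
Reagents that add atoms: none
Why: Ti(OiPr)4 binds the epoxy alcohol as its alkoxide and activates the epoxide so that the phenol attacks C-3, the benzylic carbon Cα, with inversion (Lewis acid mediated regioselective opening of a 2,3-epoxy alcohol). Cα becomes R, Cβ keeps its configuration, and the only free hydroxyl of 6 becomes Oa, which fixes the regiochemistry of ring B.

Step 6
Reactants: 7 3-{[(1R,2S)-1-[3,5-dimethoxy-4-(methoxymethoxy)phenyl]-2,3-dihydroxypropyl]oxy}-4-(prop-2-en-1-yloxy)benzaldehyde
Product: 9 3-{(R)-[3,5-dimethoxy-4-(methoxymethoxy)phenyl][(2S)-oxiran-2-yl]methoxy}-4-(prop-2-en-1-yloxy)benzaldehyde, via primary tosylate 8 (not isolated)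
Conditions: TsCl (1.05 equiv), Et3N (1.5 equiv), Bu2SnO (2 mol %), CH2Cl2, 0 °C → rt; then K2CO3 (3 equiv), MeOH, rt
Reagents that add atoms: p-toluenesulfonyl chloride, Cc1ccc(cc1)S(=O)(=O)Cl (its tosyl group is in 8 and is lost again on the way to 9)
Why: Bu2SnO forms a stannylene acetal in catalytic amount that directs sulfonylation to the primary hydroxyl; K2CO3 in MeOH then closes the β-hydroxy tosylate by intramolecular Williamson displacement at Cγ (3-exo-tet). The Cβ–O bond is not broken, so Cβ keeps its configuration.

Step 7
Reactants: 9 3-{(R)-[3,5-dimethoxy-4-(methoxymethoxy)phenyl][(2S)-oxiran-2-yl]methoxy}-4-(prop-2-en-1-yloxy)benzaldehyde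
Product: 10 3-{(R)-[3,5-dimethoxy-4-(methoxymethoxy)phenyl][(2S)-oxiran-2-yl]methoxy}-4-hydroxybenzaldehyde
Conditions: Pd(PPh3)4 (5 mol %), PhNHMe (3 equiv), THF, rt
Reagents that add atoms: none
Why: Zerovalent palladium ionises the aryl allyl ether to a π-allyl complex (Tsuji–Trost deallylation) and N-methylaniline traps the allyl group. The amine is too weak a base to ionise the liberated phenol, so the epoxide should survive until step 8.

Step 8
Reactants: 10 3-{(R)-[3,5-dimethoxy-4-(methoxymethoxy)phenyl][(2S)-oxiran-2-yl]methoxy}-4-hydroxybenzaldehyde
Product: 11 (2R,3R)-3-[3,5-dimethoxy-4-(methoxymethoxy)phenyl]-2-(hydroxymethyl)-2,3-dihydro-1,4-benzodioxine-6-carbaldehyde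
Conditions: K2CO3 (1.5 equiv), DMF (0.05 M), 60 °C
Reagents that add atoms: none
Why: K2CO3 ionises the ring B hydroxyl, made acidic by the para formyl group, and the phenoxide oxygen Ob attacks Cβ of the epoxide from the side opposite the Cβ–O bond in an SN2 step; the epoxide oxygen stays on Cγ as an alkoxide that is protonated by hydrogen carbonate, so the base is turned over. The closest known reaction type is the base-mediated cyclisation of 2-(oxiranylmethoxy)phenols to 2-(hydroxymethyl)-1,4-benzodioxanes. The 1,4-dioxane ring closes in the 6-exo-tet mode, the breaking C–O bond lying outside the new ring. The configuration at Cβ is set by inversion of the (S) epoxide carbon, whose configuration goes back to the epoxidation of step 3; Cα is a spectator, so the product is the trans (2R,3R) dioxane. The step needs attack at Cβ and not at Cγ (7-endo-tet): the four-atom tether Ob–C(aryl)–C(aryl)–Oa–Cα holds Ob on the axis of the Cβ–O bond, whereas reaching Cγ would demand a seven-membered transition state with a bent trajectory. It also needs a single nucleophile, which the substrate secures because ring A is masked as its acetal (no second phenoxide, no quinone methide at Cα) and the secondary hydroxyl no longer exists. The phenoxide is a modest nucleophile, so a dipolar aprotic solvent and gentle heating are used, and dilution keeps intermolecular opening down.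

Step 9
Reactants: 12 3,5-dihydroxybenzyl alcohol, 5-(hydroxymethyl)benzene-1,3-diol
Product: 13 [3,5-bis(methoxymethoxy)phenyl]methanol
Conditions: MOMCl (2.3 equiv), K2CO3 (3 equiv), acetone, 0 °C → rt
Reagents that add atoms: chloromethyl methyl ether, COCCl (two equivalents are incorporated)
Why: K2CO3 ionises only the phenols, so Williamson-type alkylation converts the two aryl oxygens into methoxymethyl acetals while the benzylic alcohol stays free.

Step 10
Reactants: 13 [3,5-bis(methoxymethoxy)phenyl]methanol
Product: 14 1-(bromomethyl)-3,5-bis(methoxymethoxy)benzene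
Conditions: CBr4 (1.2 equiv), PPh3 (1.2 equiv), CH2Cl2, 0 °C
Reagents that add atoms: carbon tetrabromide, BrC(Br)(Br)Br (supplies the bromine)
Why: Appel reaction: the benzylic alcohol is activated as an alkoxyphosphonium ion and displaced by bromide under neutral conditions, which the aryl acetals tolerate.

Step 11
Reactants: 14 1-(bromomethyl)-3,5-bis(methoxymethoxy)benzene
Product: 15 diethyl {[3,5-bis(methoxymethoxy)phenyl]methyl}phosphonate
Conditions: P(OEt)3 (neat, 3 equiv), 130 °C
Reagents that add atoms: triethyl phosphite, CCOP(OCC)OCC
Why: Michaelis–Arbuzov reaction: the phosphite attacks the benzylic bromide and bromide dealkylates the phosphonium ion to the phosphonate.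

Step 12
Reactants: 11 (2R,3R)-3-[3,5-dimethoxy-4-(methoxymethoxy)phenyl]-2-(hydroxymethyl)-2,3-dihydro-1,4-benzodioxine-6-carbaldehyde; 15 diethyl {[3,5-bis(methoxymethoxy)phenyl]methyl}phosphonate (1.5 equiv)
Product: 16 {(2R,3R)-6-{(E)-2-[3,5-bis(methoxymethoxy)phenyl]ethenyl}-3-[3,5-dimethoxy-4-(methoxymethoxy)phenyl]-2,3-dihydro-1,4-benzodioxin-2-yl}methanol
Conditions: KOt-Bu (3 equiv), THF, 0 °C → rt (anion of 15 formed first, then 11 added)
Reagents that add atoms: none
Why: Horner–Wadsworth–Emmons olefination: reversible addition of the benzylic phosphonate anion to the aryl aldehyde and elimination through the less congested oxaphosphetane should give the (E)-stilbene. The extra base only turns the primary alcohol into a spectator alkoxide, and with ring A masked no quinone methide can form, so Cα and Cβ are untouched.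

Step 13
Reactants: 16 {(2R,3R)-6-{(E)-2-[3,5-bis(methoxymethoxy)phenyl]ethenyl}-3-[3,5-dimethoxy-4-(methoxymethoxy)phenyl]-2,3-dihydro-1,4-benzodioxin-2-yl}methanol
Product: 17 5-{(E)-2-[(2R,3R)-3-(4-hydroxy-3,5-dimethoxyphenyl)-2-(hydroxymethyl)-2,3-dihydro-1,4-benzodioxin-6-yl]ethenyl}benzene-1,3-diol
Conditions: HCl (2 M, MeOH–H2O 9:1), 45 °C, dark
Reagents that add atoms: none
Why: Acid-catalysed transacetalisation to methanol should remove the three aryl methoxymethyl groups as dimethoxymethane under conditions mild enough for the stilbene and the Cα–Oa bond. No stereocentre is formed, and Cβ, which is not ionisable, holds the configuration.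

## Compound list

1 | sinapic acid, (2E)-3-(4-hydroxy-3,5-dimethoxyphenyl)prop-2-enoic acid | COc1cc(/C=C/C(=O)O)cc(OC)c1O | starting material
2 | methoxymethyl (2E)-3-[3,5-dimethoxy-4-(methoxymethoxy)phenyl]prop-2-enoate | COCOC(=O)/C=C/c1cc(OC)c(OCOC)c(OC)c1 | intermediate
3 | (2E)-3-[3,5-dimethoxy-4-(methoxymethoxy)phenyl]prop-2-en-1-ol | OC/C=C/c1cc(OC)c(OCOC)c(OC)c1 | intermediate
4 | {(2S,3S)-3-[3,5-dimethoxy-4-(methoxymethoxy)phenyl]oxiran-2-yl}methanol | COc1cc([C@@H]2O[C@H]2CO)cc(OC)c1OCOC | intermediate
5 | 3,4-dihydroxybenzaldehyde | O=Cc1ccc(O)c(O)c1 | starting material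
6 | 3-hydroxy-4-(prop-2-en-1-yloxy)benzaldehyde | O=Cc1ccc(OCC=C)c(O)c1 | intermediate
7 | 3-{[(1R,2S)-1-[3,5-dimethoxy-4-(methoxymethoxy)phenyl]-2,3-dihydroxypropyl]oxy}-4-(prop-2-en-1-yloxy)benzaldehyde | COc1cc([C@@H](Oc2cc(C=O)ccc2OCC=C)[C@@H](O)CO)cc(OC)c1OCOC | intermediate
8 | (2S,3R)-3-[3,5-dimethoxy-4-(methoxymethoxy)phenyl]-3-[5-formyl-2-(prop-2-en-1-yloxy)phenoxy]-2-hydroxypropyl 4-methylbenzenesulfonate | COc1cc([C@@H](Oc2cc(C=O)ccc2OCC=C)[C@@H](O)COS(=O)(=O)c2ccc(C)cc2)cc(OC)c1OCOC | intermediate
9 | 3-{(R)-[3,5-dimethoxy-4-(methoxymethoxy)phenyl][(2S)-oxiran-2-yl]methoxy}-4-(prop-2-en-1-yloxy)benzaldehyde | COc1cc([C@@H](Oc2cc(C=O)ccc2OCC=C)[C@@H]2CO2)cc(OC)c1OCOC | intermediate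
10 | 3-{(R)-[3,5-dimethoxy-4-(methoxymethoxy)phenyl][(2S)-oxiran-2-yl]methoxy}-4-hydroxybenzaldehyde | COc1cc([C@@H](Oc2cc(C=O)ccc2O)[C@@H]2CO2)cc(OC)c1OCOC | intermediate
11 | (2R,3R)-3-[3,5-dimethoxy-4-(methoxymethoxy)phenyl]-2-(hydroxymethyl)-2,3-dihydro-1,4-benzodioxine-6-carbaldehyde | COc1cc([C@H]2Oc3cc(C=O)ccc3O[C@@H]2CO)cc(OC)c1OCOC | intermediate
12 | 3,5-dihydroxybenzyl alcohol, 5-(hydroxymethyl)benzene-1,3-diol | OCc1cc(O)cc(O)c1 | starting material
13 | [3,5-bis(methoxymethoxy)phenyl]methanol | OCc1cc(OCOC)cc(OCOC)c1 | intermediate
14 | 1-(bromomethyl)-3,5-bis(methoxymethoxy)benzene | BrCc1cc(OCOC)cc(OCOC)c1 | intermediate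
15 | diethyl {[3,5-bis(methoxymethoxy)phenyl]methyl}phosphonate | CCOP(=O)(Cc1cc(OCOC)cc(OCOC)c1)OCC | intermediate
16 | {(2R,3R)-6-{(E)-2-[3,5-bis(methoxymethoxy)phenyl]ethenyl}-3-[3,5-dimethoxy-4-(methoxymethoxy)phenyl]-2,3-dihydro-1,4-benzodioxin-2-yl}methanol | COc1cc([C@H]2Oc3cc(/C=C/c4cc(OCOC)cc(OCOC)c4)ccc3O[C@@H]2CO)cc(OC)c1OCOC | intermediate
17 | 5-{(E)-2-[(2R,3R)-3-(4-hydroxy-3,5-dimethoxyphenyl)-2-(hydroxymethyl)-2,3-dihydro-1,4-benzodioxin-6-yl]ethenyl}benzene-1,3-diol | COc1cc([C@H]2Oc3cc(/C=C/c4cc(O)cc(O)c4)ccc3O[C@@H]2CO)cc(OC)c1O | target

## Step count and least certain steps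

Total step count: 13. Longest linear sequence: 9 steps (steps 1, 2, 3, 5, 6, 7, 8, 12, 13, from 1 to 17); steps 4 and 9 to 11 prepare the two side fragments.

**Step 8 (key step).** The most likely failure is loss of regiocontrol in the ring closure. Cβ is flanked by the fully substituted Cα, so attack of the phenoxide at the unhindered terminal carbon Cγ (7-endo) can compete. Because the phenoxide is stabilised by the para formyl group, the closure may also be slow enough for intermolecular epoxide opening to intrude. The fallback makes the Ob–Cβ bond by an intramolecular Mitsunobu etherification, in which Cβ carries the only free aliphatic hydroxyl. It sets out from 7. Selective silylation of the primary hydroxyl (t-BuMe2SiCl, imidazole, CH2Cl2, 0 °C) would give 3-{[(1R,2S)-3-[(tert-butyldimethylsilyl)oxy]-1-[3,5-dimethoxy-4-(methoxymethoxy)phenyl]-2-hydroxypropyl]oxy}-4-(prop-2-en-1-yloxy)benzaldehyde F1. Deallylation as in step 7 (Pd(PPh3)4, PhNHMe, THF) would give 3-{[(1R,2S)-3-[(tert-butyldimethylsilyl)oxy]-1-[3,5-dimethoxy-4-(methoxymethoxy)phenyl]-2-hydroxypropyl]oxy}-4-hydroxybenzaldehyde F2. PPh3 and diisopropyl azodicarboxylate in THF should then close the ring with inversion at Cβ, the same stereochemical course as step 8, to (2R,3R)-2-{[(tert-butyldimethylsilyl)oxy]methyl}-3-[3,5-dimethoxy-4-(methoxymethoxy)phenyl]-2,3-dihydro-1,4-benzodioxine-6-carbaldehyde F3. Bu4NF in THF removes the silyl group and the sequence comes back to the route at 11.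

**Step 5.** The most likely failures are ionisation of the benzylic C–O bond of the electron-rich aryl epoxide on titanium, which would erode the inversion at Cα; transfer of isopropoxide from titanium in place of the weakly nucleophilic phenol; and hydride transfer from isopropoxide to the formyl group. The fallback is a base-mediated opening of the O-protected epoxide with no Lewis acid. It sets out from 4. Silylation (t-BuPh2SiCl, imidazole, CH2Cl2) would give tert-butyl({(2S,3S)-3-[3,5-dimethoxy-4-(methoxymethoxy)phenyl]oxiran-2-yl}methoxy)diphenylsilane F4. The caesium phenoxide of 6 (Cs2CO3, DMF, 80 °C) should attack the benzylic carbon in an SN2 sense, because C-2 is shielded by the silyloxymethyl group and deactivated by the adjacent C–O bond, and no Payne rearrangement is possible. This would give 3-{[(1R,2S)-3-[(tert-butyldiphenylsilyl)oxy]-1-[3,5-dimethoxy-4-(methoxymethoxy)phenyl]-2-hydroxypropyl]oxy}-4-(prop-2-en-1-yloxy)benzaldehyde F5. Bu4NF in THF then brings the sequence back to the route at 7.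

**Step 3.** The most likely failure is opening of the acid-sensitive aryl epoxide by alcohols or tartrate on the titanium catalyst as it forms, with low turnover and erosion of enantiomeric purity. The fallback is a metal-free dioxirane epoxidation (Shi epoxidation) under buffered basic conditions. It sets out from 3 and uses 1,2:4,5-di-O-isopropylidene-β-L-erythro-2,3-hexodiulo-2,6-pyranose (30 mol %), KHSO5 (as its triple salt 2KHSO5·KHSO4·K2SO4), K2CO3 and Bu4NHSO4 in MeCN–CH2(OMe)2–H2O at 0 °C. This L-fructose-derived ketone is the enantiomer of the common D-fructose-derived one, which converts (E)-alkenes of this type into (R,R) epoxides, so it should give the (2S,3S) epoxide. The fallback comes back to the route at 4 and makes no new compound (F0).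

**Step 13.** The most likely failures are acid-promoted ionisation of the Cα–Oa bond, which is benzylic and para to the ring A oxygen, with epimerisation or methanolysis at Cα, and acid-promoted addition to the electron-rich stilbene. The fallback exchanges the acetals for silyl ethers and finishes with fluoride. It sets out from 16. Et3SiOTf (8 equiv) and 2,2′-bipyridyl in CH2Cl2 at 0 °C should convert the three aryl methoxymethyl ethers into aryl triethylsilyl ethers and silylate the primary alcohol, giving triethyl({(2R,3R)-6-{(E)-2-[3,5-bis(triethylsilyloxy)phenyl]ethenyl}-3-[3,5-dimethoxy-4-(triethylsilyloxy)phenyl]-2,3-dihydro-1,4-benzodioxin-2-yl}methoxy)silane F6. Bu4NF buffered with AcOH in THF at 0 °C then comes back to the route at 17.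

## Further compounds

F1 | step 8 | 3-{[(1R,2S)-3-[(tert-butyldimethylsilyl)oxy]-1-[3,5-dimethoxy-4-(methoxymethoxy)phenyl]-2-hydroxypropyl]oxy}-4-(prop-2-en-1-yloxy)benzaldehyde | COc1cc([C@@H](Oc2cc(C=O)ccc2OCC=C)[C@@H](O)CO[Si](C)(C)C(C)(C)C)cc(OC)c1OCOC
F2 | step 8 | 3-{[(1R,2S)-3-[(tert-butyldimethylsilyl)oxy]-1-[3,5-dimethoxy-4-(methoxymethoxy)phenyl]-2-hydroxypropyl]oxy}-4-hydroxybenzaldehyde | COc1cc([C@@H](Oc2cc(C=O)ccc2O)[C@@H](O)CO[Si](C)(C)C(C)(C)C)cc(OC)c1OCOC
F3 | step 8 | (2R,3R)-2-{[(tert-butyldimethylsilyl)oxy]methyl}-3-[3,5-dimethoxy-4-(methoxymethoxy)phenyl]-2,3-dihydro-1,4-benzodioxine-6-carbaldehyde | COc1cc([C@H]2Oc3cc(C=O)ccc3O[C@@H]2CO[Si](C)(C)C(C)(C)C)cc(OC)c1OCOC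
F4 | step 5 | tert-butyl({(2S,3S)-3-[3,5-dimethoxy-4-(methoxymethoxy)phenyl]oxiran-2-yl}methoxy)diphenylsilane | COc1cc([C@@H]2O[C@H]2CO[Si](c3ccccc3)(c3ccccc3)C(C)(C)C)cc(OC)c1OCOC
F5 | step 5 | 3-{[(1R,2S)-3-[(tert-butyldiphenylsilyl)oxy]-1-[3,5-dimethoxy-4-(methoxymethoxy)phenyl]-2-hydroxypropyl]oxy}-4-(prop-2-en-1-yloxy)benzaldehyde | COc1cc([C@@H](Oc2cc(C=O)ccc2OCC=C)[C@@H](O)CO[Si](c2ccccc2)(c2ccccc2)C(C)(C)C)cc(OC)c1OCOC
F0 | step 3 | none | none
F6 | step 13 | triethyl({(2R,3R)-6-{(E)-2-[3,5-bis(triethylsilyloxy)phenyl]ethenyl}-3-[3,5-dimethoxy-4-(triethylsilyloxy)phenyl]-2,3-dihydro-1,4-benzodioxin-2-yl}methoxy)silane | COc1cc([C@H]2Oc3cc(/C=C/c4cc(O[Si](CC)(CC)CC)cc(O[Si](CC)(CC)CC)c4)ccc3O[C@@H]2CO[Si](CC)(CC)CC)cc(OC)c1O[Si](CC)(CC)CC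
A1 | alternative 1 | (5R,6R)-5-[4-(benzyloxy)-3,5-dimethoxyphenyl]-6-{[(tert-butyldimethylsilyl)oxy]methyl}-1,4-dioxan-2-one | COc1cc([C@H]2OCC(=O)O[C@@H]2CO[Si](C)(C)C(C)(C)C)cc(OC)c1OCc1ccccc1
A2 | alternative 1 | methyl coumalate, methyl 2-oxo-2H-pyran-5-carboxylate | COC(=O)C1=COC(=O)C=C1
A3 | alternative 1 | methyl (2R,3R)-3-[4-(benzyloxy)-3,5-dimethoxyphenyl]-2-[(tert-butyldimethylsilyloxy)methyl]-2,3-dihydro-1,4-benzodioxine-6-carboxylate | COc1cc([C@H]2Oc3cc(C(=O)OC)ccc3O[C@@H]2CO[Si](C)(C)C(C)(C)C)cc(OC)c1OCc1ccccc1
A4 | alternative 2 | 3-hydroxy-4-{[(2S)-1-hydroxy-3-(4-hydroxy-3,5-dimethoxyphenyl)propan-2-yl]oxy}benzaldehyde | COc1cc(C[C@@H](CO)Oc2ccc(C=O)cc2O)cc(OC)c1O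
A5 | alternative 2 | (2R,3R)-3-(4-hydroxy-3,5-dimethoxyphenyl)-2-(hydroxymethyl)-2,3-dihydro-1,4-benzodioxine-6-carbaldehyde | COc1cc([C@H]2Oc3cc(C=O)ccc3O[C@@H]2CO)cc(OC)c1O
A6 | alternative 3 | 3-{[(2R)-3-(benzyloxy)-2-hydroxy-1-(4-hydroxy-3,5-dimethoxyphenyl)propyl]oxy}-4-fluorobenzaldehyde (either configuration at C-1 of the propyl chain) | COc1cc(C(Oc2cc(C=O)ccc2F)[C@H](O)COCc2ccccc2)cc(OC)c1O
A7 | alternative 3 | (2R,3R)-2-[(benzyloxy)methyl]-3-(4-hydroxy-3,5-dimethoxyphenyl)-2,3-dihydro-1,4-benzodioxine-6-carbaldehyde | COc1cc([C@H]2Oc3cc(C=O)ccc3O[C@@H]2COCc2ccccc2)cc(OC)c1O
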